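Readings and results are calculated for substances that don't exist; the scatter is artificial.

The pitfall sits in the loading: a charge in mol% is tied to the substrate, so a more dilute flask also holds less catalyst, and carrying a percent yield from one flask to another quietly assumes an order in substrate.

| flask | substrate | reagent | free catalyst | temperature | remark | time |
|---|---|---|---|---|---|---|
| north-east | 0.067 M | 2 equiv | 0.5 mol% | −10 °C | run made earlier |  |
| south-west | 0.15 M | 2 equiv | 0.5 mol% | 10 °C | run made earlier |  |
| teal | 0.10 M | 2.00 equiv | 0.5 mol% | 25 °C |  | 30 h |
| amber | 0.10 M | 2.00 equiv | 0.5 mol% | 10 °C |  | 30 h |
| green | 0.10 M | 2.00 equiv | 0.5 mol% |  | at −5 °C until 15 h, from then on at 25 °C | 30 h |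
| red | 0.10 M | 2.00 equiv | 0.5 mol% | −5 °C |  | 30 h |

| run | time / h | target / % | substrate / % |
|---|---|---|---|
| north-east | 30.0 | 2.0 | 97.4 |
| north-east | 72.0 | 3.9 | 95.0 |
| north-east | 120 | 8.8 | 92.0 |
| north-east | 144 | 9.3 | 90.4 |
| south-west | 6.00 | 6.5 | 94.1 |
| south-west | 15.0 | 13.5 | 86.7 |
| south-west | 30.0 | 24.8 | 73.8 |
| south-west | 48.0 | 36.5 | 64.7 |

(standard deviation of a reading: 0.5 percentage points)

- the analysis behind the earlier runs scatters by 0.5 percentage points, standard deviation
- steps under discussion: reagent + free catalyst -> catalyst intermediate A; substrate + catalyst intermediate A -> catalyst intermediate B; catalyst intermediate B -> catalyst intermediate C; catalyst intermediate C -> free catalyst + target; 2 catalyst intermediate A -> spent catalyst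

* which flask leads in amount of target, in percent of the substrate charged ("all alike" within 1.5 percentage points) (teal / amber / green / red / all alike)
* how much target is there at the end, in percent of the substrate charged: teal
* how much target is there at the end, in percent of the substrate charged: amber
* how much target is there at the end, in percent of the substrate charged: green
* how much target is there at the end, in percent of the substrate charged: red

Two chemists argue at the board about one concentration, c(substrate), and whether it sets the rate. The south-west run gained 6.5 % target in its first 6.00 h, but 12 percentage points in its last 18.0 h, so the rate fell.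

The first chemist says the rate fell with c(substrate): the rate is first order in substrate and in catalyst. At fixed temperature and equivalents, the south-west run at 30.0 h then reads 12.7 /M/h. This is the per-catalyst constant κ: the natural logarithm of charged substrate over substrate not yet turned to target, divided by the catalyst concentration charged and by the time.

The second chemist says the catalyst is saturated with substrate, so the rate is zero order in it, and the fall comes from catalyst dying as two catalyst intermediate A join to spent catalyst. This view holds for a flask whose catalyst stands mostly as catalyst intermediates B and C, the forms that carry substrate, and these readings do not show where the catalyst stands.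

Amber parts them, because it shares 10 °C and the loading with the south-west run but holds 0.10 M substrate against 0.15 M. On the saturated view, each catalyst turns over at the same pace and the catalyst per substrate is unchanged, but amber's catalyst is more dilute than in the south-west run, and two catalyst intermediate A must meet to die, so amber loses its catalyst more slowly and reaches 24.8 % or more at 30 h. With κ, my own reckoning for amber gives 17.3 %.

The forecast takes the first side, saying the south-west run “fits first-order decay in substrate”, but its amber figure stands above mine. It gives 47 % for teal, 19.5 % for amber, 28 % for green and 4.5 % for red, with teal leading.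

The flasks give 45.8 % for teal, 17.9 % for amber, 28.7 % for green and 5.11 % for red, so teal leads.

    reagent + free catalyst → catalyst intermediate A (k = 0.00790 /M/s, Ea = 48.0 kJ/mol)
    substrate + catalyst intermediate A → catalyst intermediate B (k = 0.0530 /M/s, Ea = 69.0 kJ/mol)
    catalyst intermediate B → catalyst intermediate C (k = 0.580 /s, Ea = 62.0 kJ/mol)
    catalyst intermediate C → free catalyst + target (k = 0.600 /s, Ea = 69.0 kJ/mol)
    2 catalyst intermediate A → spent catalyst (k = 0.0660 /M/s, Ea = 69.0 kJ/mol)
    (constants at 25 °C)

Amber's 17.9 % lies below the floor of 24.8 % that the saturated view set, and read from amber, κ is 13.1 /M/h against 12.7 /M/h. At amber's end, catalyst intermediates B and C together held 0.396 % of the catalyst, hardly any. Green's neighbour charged with 0.25 M substrate keeps green's loading and temperature course, so κ multiplies green's logarithm by 2.50 and gives 57.1 %; that flask holds 54.3 %.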